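## The problem

The target is a cycloheptane (C1, C5, C6, C7, C8, C9, C10) cis-fused across C6–C7 to an α-methyl-γ-butyrolactone (C11, C12, ring oxygen on C6; C13 is the lactone methyl). C1 carries a tertiary hydroxyl and a 3-hydroxybutanoyl chain (C2 ketone, C3, C4 carbinol, C15 methyl), C5 carries an angelate, and C10 a methyl group (C14). Six of the seven stereocentres are contiguous: the C6–O, C7–C11, C10–CH3 and C1–OH bonds lie on one face of the seven-membered ring, the C5–O and C1–C2 bonds on the other, and H6, H7 and H11 are all cis on the lactone. The ring centres can relay information to one another, but C4 is too remote and is best bought from the chiral pool. C11 is the kinetically protonated epimer (methyl on the concave face) and must not be left to equilibrate. At C1 the hydroxyl is anti to the C5 oxygen, which is the opposite of what addition of a carbon nucleophile to an α-alkoxy ketone delivers, so the oxygen has to be added to an sp2 C1 that already carries C2. The angelate (Z to E isomerisation, conjugate addition, hydrogenation), the β-hydroxy ketone (retro-aldol, dehydration), the tertiary α-ketol and the enolisable lactone will not survive strong base, strong acid or reducing metals, so they are unveiled late. The enabling feature is the trans-dioxygenated C5–C6 edge next to carbonyl-level C1: C6, C7, C8, C9 and the lactone oxygen are the five atoms of furan, and C5–C1–C10 is an alkoxy-substituted oxyallyl cation.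

## Retrosynthesis

**Endgame, 29 back to 24 and 25.** The last bonds made are the C5–O acyl bond, the C2 carbonyl and the free C4 hydroxyl. Target 29 comes from silyl ether 28, 28 from diol 27 by oxidation of the secondary C2 carbinol, and 27 from acetonide 26. The angelate is attached to alcohol 24 with angelic acid 25 while C5–OH is the only free hydroxyl, so no selectivity between hydroxyls is asked for and the β-hydroxy ketone never meets a base.

**Lactone, 24 back to 17.** The C12–O6 acyl bond is cut rather than C7–C11, because the oxygen on C6 is already in place and cis to the carbon branch. Alcohol 24 arises from alkene 23 by one hydrogenation that saturates C8=C9 and removes the auxiliary. C11 in 23 is set by kinetic protonation of enolate 22, so lactone 21 may be an epimer mixture. Lactone 21 comes from diol 19, and 19 from the isopropenyl alcohol 17 by hydroboration. The forward steps ask only for chemoselectivity between a 1,1-disubstituted and a ring alkene, and for convex-face protonation.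

**Bridge opening, 17 back to 16.** Cutting C7–C11 while reconnecting C9 to the C6 oxygen leads to the oxygen-bridged bicycle 16. A syn SN2′ attack by an isopropenyl nucleophile gives the cis C6–O/C7–C relationship directly. The forward step must choose C7 over C8; this is the least secure demand of the plan.

**Side chain, 16 back to 11 and 12.** Removing the acetonide (16 from 15) and the silyl ether (15 from 14) and cutting C2–C3 in triol 14 gives the α-hydroxy aldehyde 11 and a two-carbon nucleophile made from (S)-propylene oxide 12. C4 then comes from the chiral pool. The C2 carbinol configuration is irrelevant because C2 ends as a ketone.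

**C1, 11 back to 8.** The C1–O bond is cut before the C1–C2 bond: aldehyde 11 comes from the exocyclic enol ether 9 by epoxidation on the bridge side, and 9 from ketone 8 by a one-carbon Wittig reaction. Adding a carbon nucleophile to 8 would put the carbon on the bridge side and the hydroxyl on the wrong face. The rigid bicycle is kept for this step so that the oxidant has one open face.

**C10 methyl, 8 back to 7.** The C10–C14 bond is cut to the parent ketone 7; alkylation of its α′-enolate on the bridge side gives the axial methyl group.

**Key disconnection, 7 back to 4 and 5.** C5–C6 and C9–C10 are cut together, which returns furan 5 and the silyl enol ether acetal 4. This removes the ring and three stereocentres in one step. The forward reaction must place the ether equatorial and pick one enantiomer of the bicycle.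

**Cation precursor, 4 back to 1 and 2.** Enol ether 4 comes from mixed acetal 3, and 3 from 1,1-dimethoxypropan-2-one 1 and (S)-1-phenylethanol 2. Only one methoxy group is exchanged: one equivalent of auxiliary is enough, the methoxy group is the one that leaves in the key step, and forcing a second exchange would risk ionising the benzylic alcohol.

## Roads not taken

**Alternative 1:** Ring expansion of cis-dihydrocarvone A1. The cut is at C1–C5 and C5–C6; in the forward sense a Lewis-acid-promoted insertion of a silylated diazomethane carbon, with migration of the ring methylene, would give cycloheptanone A2. Its merits are real: A1 is cheap and enantiopure, the C10 methyl and the three-carbon branch on C7 are present from the start in the correct cis relationship, and no auxiliary is needed. In securing C7, C10 and the C11–C13 carbons it is better than the chosen plan, which must gamble on the regiochemistry of a bridge opening. Its weakness is that A2 has no oxygen at C5 or C6 and none of the three oxygenated ring stereocentres. C6 is a β-methylene with no handle, the migrating group in the insertion (methylene against methine) is not fully controlled, and every oxidation must be done on a flexible ring without a rigid bias. The chosen plan sets against this a single step that delivers the C5/C6 oxygen pattern, the absolute configuration and a bicycle whose bridge controls C10 and C1.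

**Alternative 2:** Claisen ring expansion of a 2-methylene-5-alkenyl tetrahydrofuran to cycloheptenone A3. The cut is at C6–C7, and the forward step breaks the ring O–C9 bond in a chair transition state. It transfers chirality cleanly to C7, carries C11 in with the side chain, includes the C10 methyl and a C1 oxygen, and leaves the C8=C9 alkene exactly where hydrogenation can remove it. For C7 and C11 it is more convincing than the chosen plan, which corrects C11 by a protonation and relies on a regioselective opening for C7. Against it, the ketone of A3 sits at C5 and C6 is a bare methylene, so C5, C6 and C1 all need redox changes, and C1 still has to be made quaternary from a ketone with the same facial problem. The tetrahydrofuran precursor with its stereocentres and exocyclic enol ether is itself a long synthesis. The chosen plan reaches the oxygenated seven-membered ring in three steps from commodity chemicals.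

**Alternative 3:** Radical 7-exo closure onto a butenolide to give lactone A4. The cut is at C7–C8; a primary alkyl radical generated from an iodide with a silane chain carrier would add to the butenolide β-carbon and the lactone radical would be reduced. If it worked it would be the shortest endgame of all, since A4 already holds six ring stereocentres, the lactone and a C1 ester ready for chain extension; in this respect it is better than the chosen plan. Its weak points are the key step and the precursor. Seven-membered radical closures of primary radicals compete poorly with direct reduction and 1,5-hydrogen transfer. The configurations at C7 and C11 depend on weakly biased radical addition and hydrogen transfer. The dioxolane spanning the trans C1/C5 oxygens adds strain to the forming ring. The acyclic precursor with its C1, C5, C6 and C10 stereocentres needs a long linear sequence. The chosen plan has a key step of a known reaction type on exactly these partners and leaves its uncertainties to later steps that have fallbacks.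

Key step: step 3

Assumption: the (S)-1-phenylethyl group is taken to direct furan to the face of the cation that gives the (1R,2S,5R) bicycle 7; if the sense of induction is the opposite, (R)-1-phenylethanol is used and nothing else in the route changes.

Step 1
Reactants: 1 1,1-dimethoxypropan-2-one; 2 (S)-1-phenylethanol
Product: 3 1-methoxy-1-[(S)-1-phenylethoxy]propan-2-one (both epimers at the acetal carbon)
Conditions: 2 (1 equiv), p-TsOH·H2O (cat.), neat, 60 °C, reduced pressure (MeOH removed)
Reagents that add atoms: none
Why: Acid-catalysed transacetalisation through the methoxy oxocarbenium ion; one equivalent of alcohol and removal of methanol should stop the exchange at the mixed acetal. The benzylic C–O bond is not broken, so the auxiliary keeps its configuration, and the acetal stereocentre is planarised again in step 3.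

Step 2
Reactants: 3 1-methoxy-1-[(S)-1-phenylethoxy]propan-2-one
Product: 4 3-methoxy-3-[(S)-1-phenylethoxy]-2-(triethylsilyloxy)prop-1-ene
Conditions: LiN(i-Pr)2, THF, −78 °C; Et3SiCl, −78 → 0 °C
Reagents that add atoms: chlorotriethylsilane, CC[Si](Cl)(CC)CC
Why: Kinetic deprotonation should occur at the methyl group, since the acetal methine is hindered and flanked by two oxygens; O-silylation of the enolate gives the silyl enol ether. The triethylsilyl group is chosen because it survives isolation better than trimethylsilyl.

Step 3
Reactants: 4 3-methoxy-3-[(S)-1-phenylethoxy]-2-(triethylsilyloxy)prop-1-ene; 5 furan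
Product: 7 (1R,2S,5R)-2-[(S)-1-phenylethoxy]-8-oxabicyclo[3.2.1]oct-6-en-3-one (ether equatorial and trans to the oxygen bridge), via alkoxy-siloxyallyl cation 6 (not isolated)
Conditions: furan (5 equiv), Me3SiOTf (0.1 equiv), CH2Cl2, −95 °C
Reagents that add atoms: none
Why: Me3SiOTf ionises the mixed acetal at the less hindered and more basic methoxy oxygen and leaves the Z-configured 1-alkoxy-2-siloxyallyl cation 6, in which the ether oxygen and the silyloxy group are on the same side. The cation adds across the two α-carbons of furan: its oxocarbenium end bonds first (C5–C6) and the enol silane end then bonds to the other α-carbon (C9–C10), a concerted-asynchronous or rapidly stepwise [4+3] cycloaddition whose closest known reaction type is the Lewis-acid-triggered [4+3] cycloaddition of α-alkoxy silyl enol ether acetals with furan. The one ring that closes is the seven-membered carbocycle, and it closes in the second bond formation, an intramolecular attack of the silyl enol ether on the furan-derived oxocarbenium ion that can only occur suprafacially, so the two bridgehead hydrogens are cis and the oxygen becomes a one-atom bridge. The C5 stereocentre is set by the Z geometry of the cation together with the compact approach of furan, which should place the ether equatorial and trans to the bridge. The absolute sense at C5, C6 and C9 is set by the 1-phenylethyl group, whose phenyl ring shields one face of the planar cation when its C–H bond lies in the oxocarbenium plane. The step therefore needs equatorial placement and facial selectivity; the first is secured by the cation geometry and the second by the auxiliary at very low temperature, and the minor isomer is a diastereomer that chromatography can remove. Et3SiOTf is released after each cycloaddition and ionises the next acetal, so a catalytic amount of silyl triflate should suffice.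

Step 4
Reactants: 7 (1R,2S,5R)-2-[(S)-1-phenylethoxy]-8-oxabicyclo[3.2.1]oct-6-en-3-one
Product: 8 4-methyl-2-[(S)-1-phenylethoxy]-8-oxabicyclo[3.2.1]oct-6-en-3-one (bicycle as in 7; methyl axial and cis to the oxygen bridge)
Conditions: LiN(i-Pr)2, THF, −78 °C; MeI, −78 → −40 °C
Reagents that add atoms: iodomethane, CI
Why: Kinetic enolisation of an α-alkoxy ketone should occur at the unsubstituted α′ carbon (C10), and the enolate is alkylated on the face of the oxygen bridge because the etheno bridge blocks the other face; this gives the axial methyl group cis to the bridge. The axial epimer is the kinetic one, so excess base and warming are avoided.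

Step 5
Reactants: 8 4-methyl-2-[(S)-1-phenylethoxy]-8-oxabicyclo[3.2.1]oct-6-en-3-one
Product: 9 3-(methoxymethylidene)-4-methyl-2-[(S)-1-phenylethoxy]-8-oxabicyclo[3.2.1]oct-6-ene (ring stereocentres as in 8; either enol ether geometry)
Conditions: (MeOCH2)PPh3Cl, KN(SiMe3)2, THF, 0 °C; then 8, 0 °C → rt
Reagents that add atoms: (methoxymethyl)triphenylphosphonium chloride, COC[P+](c1ccccc1)(c1ccccc1)c1ccccc1.[Cl-]
Why: Wittig reaction with the small methoxymethylene ylide, which is known to olefinate hindered ketones, installs C2. The C10 hydrogen of 8 is equatorial and poorly aligned for enolisation, which should protect the axial methyl group from epimerisation; the enol ether geometry is lost in step 6.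

Step 6
Reactants: 9 3-(methoxymethylidene)-4-methyl-2-[(S)-1-phenylethoxy]-8-oxabicyclo[3.2.1]oct-6-ene
Product: 11 3-hydroxy-4-methyl-2-[(S)-1-phenylethoxy]-8-oxabicyclo[3.2.1]oct-6-ene-3-carbaldehyde (hydroxyl cis to the oxygen bridge and to the methyl group; formyl group on the side of the etheno bridge), via spiro methoxy epoxide 10 (not isolated)
Conditions: dimethyldioxirane (acetone solution), CH2Cl2, −78 → −20 °C; then H2O, silica gel
Reagents that add atoms: dimethyldioxirane, CC1(C)OO1; water, O
Why: Epoxidation of an enol ether followed by hydrolytic opening (a Rubottom-type oxidation); the electron-rich enol ether should react far faster than the ring alkene, which is deactivated by two allylic oxygens. The oxidant should approach from the side of the oxygen bridge, because the etheno bridge closes the other face and the allylic C5 ether also directs attack anti to itself; the C1–O bond formed there is kept when the epoxide opens through the oxocarbenium ion, which sets C1.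

Step 7
Reactants: 11 3-hydroxy-4-methyl-2-[(S)-1-phenylethoxy]-8-oxabicyclo[3.2.1]oct-6-ene-3-carbaldehyde; 12 (S)-propylene oxide
Product: 14 1-{3-hydroxy-4-methyl-2-[(S)-1-phenylethoxy]-8-oxabicyclo[3.2.1]oct-6-en-3-yl}butane-1,3-diol (3S at the methyl carbinol C4; both epimers at C2; ring as in 11), via lithium (S)-1-lithiopropan-2-olate 13 (not isolated)
Conditions: 12, lithium 4,4′-di-tert-butylbiphenylide (2 equiv), THF, −78 °C; then 11 (13 in 2.2-fold amount), −78 °C; H2O
Reagents that add atoms: none
Why: Reductive lithiation of the epoxide at its primary C–O bond gives a β-oxido organolithium, which cannot eliminate because the leaving group would be an oxide dianion; it adds to the aldehyde to form C2–C3. The C4–O bond is never broken, so C4 is S as in the epoxide; one equivalent of 13 is spent on the tertiary hydroxyl proton, and the C2 configuration does not matter.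

Step 8
Reactants: 14 1-{3-hydroxy-4-methyl-2-[(S)-1-phenylethoxy]-8-oxabicyclo[3.2.1]oct-6-en-3-yl}butane-1,3-diol
Product: 15 the C4 tert-butyldiphenylsilyl ether of 14 (tertiary C1 and secondary C2 hydroxyls free)
Conditions: t-BuPh2SiCl, imidazole, DMF, 0 °C → rt
Reagents that add atoms: tert-butyl(chloro)diphenylsilane, CC(C)(C)[Si](Cl)(c1ccccc1)c1ccccc1
Why: Silylation should take the unhindered methyl carbinol and leave the neopentyl-type C2 hydroxyl and the tertiary C1 hydroxyl. The diphenylsilyl ether is chosen because it must survive the acid of step 16.

Step 9
Reactants: 15 the C4 tert-butyldiphenylsilyl ether of 14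
Product: 16 the C1,C2-acetonide of 15 (2,2-dimethyl-1,3-dioxolane spiro-fused at C1; ring as in 11)
Conditions: Me2C(OMe)2, PPTS (cat.), CH2Cl2, rt
Reagents that add atoms: 2,2-dimethoxypropane, COC(C)(C)OC
Why: Acid-catalysed ketal exchange closes the five-membered dioxolane on the vicinal diol. It removes every acidic hydroxyl and masks C2 at the carbinol level for the organolithium, oxidation and enolate steps that follow.

Step 10
Reactants: 16 the C1,C2-acetonide of 15
Product: 17 cyclohept-8-ene with 5-[(S)-1-phenylethoxy], 6-hydroxy, 7-(prop-1-en-2-yl), 10-methyl and the C1 dioxolane chain (6-OH, 7-isopropenyl, 10-methyl and the C1–O bond on one face; the C5 ether on the other)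
Conditions: CH2=C(Br)CH3, t-BuLi (2 equiv), Et2O, −78 °C; then 16, TMEDA, −78 → 0 °C; H2O
Reagents that add atoms: 2-bromopropene, CC(Br)=C
Why: Syn SN2′ ring opening of an oxabicyclic alkene by an organolithium: lithium coordinates the bridging oxygen and the carbon is delivered to the bridge-side face of the strained alkene, so the new C7–C11 bond is cis to the C6 oxygen while the double bond moves to C8=C9. Attack at C7 with cleavage of C9–O is expected because the C6–O bond is strengthened inductively by the vicinal C5 ether and is the poorer leaving bond; this regiochemistry is the main uncertainty of the route.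

Step 11
Reactants: 17 cyclohept-8-ene with 5-[(S)-1-phenylethoxy], 6-hydroxy, 7-(prop-1-en-2-yl), 10-methyl and the C1 dioxolane chain
Product: 19 the 6,12-diol in which the isopropenyl group has become a 1-hydroxypropan-2-yl group (both C11 epimers), via B-alkyl-9-borabicyclo[3.3.1]nonane 18 (not isolated)
Conditions: 9-BBN (3 equiv), THF, 0 °C → rt; then NaOH, H2O2, 0 °C
Reagents that add atoms: hydrogen peroxide, OO
Why: Anti-Markovnikov hydroboration and oxidation; 9-BBN reacts far faster with a 1,1-disubstituted terminal alkene than with a cis ring alkene, so C8=C9 should survive. No selectivity at C11 is needed because step 13 resets that centre.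

Step 12
Reactants: 19 the 6,12-diol
Product: 21 cis-fused γ-lactone (C12 carbonyl on the C6 oxygen; both C11 epimers), via lactol 20 (not isolated)
Conditions: TEMPO (cat.), PhI(OAc)2, CH2Cl2, rt
Reagents that add atoms: none
Why: Oxoammonium oxidation of the primary alcohol gives the aldehyde, which closes on the cis C6 hydroxyl to the five-membered lactol and is oxidised again to the lactone. The secondary C6 hydroxyl is oxidised much more slowly, and the acetonide keeps the C1/C2 glycol out of reach of the iodine reagent.

Step 13
Reactants: 21 cis-fused γ-lactone (both C11 epimers)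
Product: 23 cis-fused γ-lactone with the C11 methyl cis to C8 (H6 H7 H11 all cis), via lithium enolate 22 (not isolated)
Conditions: LiN(i-Pr)2, THF, −78 °C; then AcOH (in THF), −78 °C
Reagents that add atoms: none
Why: Both epimers give the same lactone enolate, and kinetic protonation should occur on the convex face of the cis-fused bicycle, the face of H7. This places H11 cis to H7 and the methyl group on the concave side as in the target; the quench is done cold and irreversibly because this is the less stable epimer.

Step 14
Reactants: 23 cis-fused γ-lactone with the C11 methyl cis to C8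
Product: 24 the saturated lactone with a free C5 hydroxyl (acetonide and silyl ether intact)
Conditions: H2 (1 atm), 10% Pd/C, EtOAc, rt
Reagents that add atoms: none
Why: Heterogeneous hydrogenation saturates the disubstituted C8=C9 alkene, and hydrogenolysis of the benzylic C–O bond removes the 1-phenylethyl group as ethylbenzene, leaving the oxygen on C5. No stereocentre is formed or put at risk.

Step 15
Reactants: 24 the saturated lactone with a free C5 hydroxyl; 25 angelic acid
Product: 26 the C5 angelate of 24
Conditions: 25, 2,4,6-Cl3C6H2COCl, Et3N, toluene, rt; then 24, 80 °C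
Reagents that add atoms: none
Why: Yamaguchi esterification through the mixed anhydride, run without a nucleophilic amine catalyst, is the usual way to attach an angelate without Z to E isomerisation. C5–OH is the only free hydroxyl, so no selectivity is required, though the hindered position may demand excess anhydride.

Step 16
Reactants: 26 the C5 angelate of 24
Product: 27 the C1,C2-diol (angelate, lactone and C4 silyl ether intact)
Conditions: AcOH–H2O (4:1), 40 °C
Reagents that add atoms: none
Why: Mild aqueous acid hydrolyses the dioxolane; the tert-butyldiphenylsilyl ether, the lactone and the angelate should be stable under these conditions. Migration of the angelate to the tertiary hydroxyl is not expected.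

Step 17
Reactants: 27 the C1,C2-diol
Product: 28 the C2 ketone (tertiary C1 hydroxyl free; C4 silyl ether)
Conditions: Dess–Martin periodinane, CH2Cl2, 0 °C → rt
Reagents that add atoms: none
Why: Dess–Martin oxidation converts the only secondary alcohol into the ketone; the tertiary alcohol cannot be oxidised, and the neutral conditions spare the angelate and the new α-ketol.

Step 18
Reactants: 28 the C2 ketone
Product: 29 CNP0321985.2 (target)
Conditions: HF·pyridine, THF, pyridine, 0 °C → rt
Reagents that add atoms: none
Why: Fluoride cleavage of the silyl ether under buffered, weakly acidic conditions frees the C4 hydroxyl. Basic fluoride sources are avoided because they could cause retro-aldol cleavage or dehydration of the β-hydroxy ketone.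

## Compound list

1 | 1,1-dimethoxypropan-2-one | CC(=O)C(OC)OC | starting material
2 | (S)-1-phenylethanol | C[C@H](O)c1ccccc1 | starting material
3 | 1-methoxy-1-[(S)-1-phenylethoxy]propan-2-one (both acetal epimers) | CC(=O)C(OC)O[C@@H](C)c1ccccc1 | intermediate
4 | 3-methoxy-3-[(S)-1-phenylethoxy]-2-(triethylsilyloxy)prop-1-ene | C=C(O[Si](CC)(CC)CC)C(OC)O[C@@H](C)c1ccccc1 | intermediate
5 | furan | c1ccoc1 | starting material
6 | (Z)-1-[(S)-1-phenylethoxy]-2-(triethylsilyloxy)allyl cation, triflate (not isolated) | [CH2+]/C(O[Si](CC)(CC)CC)=C/O[C@@H](C)c1ccccc1.[O-]S(=O)(=O)C(F)(F)F | intermediate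
7 | (1R,2S,5R)-2-[(S)-1-phenylethoxy]-8-oxabicyclo[3.2.1]oct-6-en-3-one | C[C@@H](c1ccccc1)O[C@H]1[C@H]2C=C[C@H](O2)CC1=O | intermediate
8 | 4-methyl derivative of 7, methyl axial and cis to the oxygen bridge | C[C@@H](c1ccccc1)O[C@H]1[C@H]2C=C[C@H](O2)[C@H](C)C1=O | intermediate
9 | 3-(methoxymethylidene) derivative of 8 | C[C@@H](c1ccccc1)O[C@H]1[C@H]2C=C[C@H](O2)[C@H](C)C1=COC | intermediate
10 | spiro methoxy epoxide of 9, epoxide oxygen on the side of the oxygen bridge (not isolated) | C[C@@H](c1ccccc1)O[C@H]1[C@H]2C=C[C@H](O2)[C@H](C)[C@@]1(O3)C3OC | intermediate
11 | α-hydroxy aldehyde: 3-hydroxy-4-methyl-2-[(S)-1-phenylethoxy]-8-oxabicyclo[3.2.1]oct-6-ene-3-carbaldehyde, hydroxyl cis to the oxygen bridge | C[C@@H](c1ccccc1)O[C@H]1[C@H]2C=C[C@H](O2)[C@H](C)[C@@]1(O)C=O | intermediate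
12 | (S)-propylene oxide | C[C@H]1CO1 | starting material
13 | lithium (S)-1-lithiopropan-2-olate (not isolated) | [Li]C[C@H](C)O[Li] | intermediate
14 | triol: C1 tertiary, C2 secondary (both epimers) and (S)-C4 hydroxyls on the bicycle of 11 | C[C@@H](c1ccccc1)O[C@H]1[C@H]2C=C[C@H](O2)[C@H](C)[C@@]1(O)C(O)C[C@H](C)O | intermediate
15 | C4 tert-butyldiphenylsilyl ether of 14 | C[C@@H](c1ccccc1)O[C@H]1[C@H]2C=C[C@H](O2)[C@H](C)[C@@]1(O)C(O)C[C@H](C)O[Si](c3ccccc3)(c4ccccc4)C(C)(C)C | intermediate
16 | C1,C2-acetonide of 15 | C[C@@H](c1ccccc1)O[C@H]1[C@H]2C=C[C@H](O2)[C@H](C)[C@@]1(OC(C)(C)O3)C3C[C@H](C)O[Si](c4ccccc4)(c5ccccc5)C(C)(C)C | intermediate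
17 | ring-opened cycloheptenol: 6-OH and 7-isopropenyl cis, C8=C9 alkene | C[C@@H](c1ccccc1)O[C@H]1[C@H](O)[C@H](C(C)=C)C=C[C@H](C)[C@@]1(OC(C)(C)O3)C3C[C@H](C)O[Si](c4ccccc4)(c5ccccc5)C(C)(C)C | intermediate
18 | B-alkyl-9-borabicyclo[3.3.1]nonane from 17 (not isolated) | C[C@@H](c1ccccc1)O[C@H]1[C@H](O)[C@H](C(C)CB6C7CCCC6CCC7)C=C[C@H](C)[C@@]1(OC(C)(C)O3)C3C[C@H](C)O[Si](c4ccccc4)(c5ccccc5)C(C)(C)C | intermediate
19 | 6,12-diol (both C11 epimers) | C[C@@H](c1ccccc1)O[C@H]1[C@H](O)[C@H](C(C)CO)C=C[C@H](C)[C@@]1(OC(C)(C)O3)C3C[C@H](C)O[Si](c4ccccc4)(c5ccccc5)C(C)(C)C | intermediate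
20 | lactol from 19 (not isolated) | C[C@@H](c1ccccc1)O[C@H]1[C@@H]2OC(O)C(C)[C@@H]2C=C[C@H](C)[C@@]1(OC(C)(C)O3)C3C[C@H](C)O[Si](c4ccccc4)(c5ccccc5)C(C)(C)C | intermediate
21 | cis-fused γ-lactone (both C11 epimers) | C[C@@H](c1ccccc1)O[C@H]1[C@@H]2OC(=O)C(C)[C@@H]2C=C[C@H](C)[C@@]1(OC(C)(C)O3)C3C[C@H](C)O[Si](c4ccccc4)(c5ccccc5)C(C)(C)C | intermediate
22 | lithium enolate of 21 (not isolated) | C[C@@H](c1ccccc1)O[C@H]1[C@@H]2OC(O[Li])=C(C)[C@@H]2C=C[C@H](C)[C@@]1(OC(C)(C)O3)C3C[C@H](C)O[Si](c4ccccc4)(c5ccccc5)C(C)(C)C | intermediate
23 | cis-fused γ-lactone, C11 methyl cis to C8 | C[C@@H](c1ccccc1)O[C@H]1[C@@H]2OC(=O)[C@H](C)[C@@H]2C=C[C@H](C)[C@@]1(OC(C)(C)O3)C3C[C@H](C)O[Si](c4ccccc4)(c5ccccc5)C(C)(C)C | intermediate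
24 | saturated lactone with free C5 hydroxyl | O[C@H]1[C@@H]2OC(=O)[C@H](C)[C@@H]2CC[C@H](C)[C@@]1(OC(C)(C)O3)C3C[C@H](C)O[Si](c4ccccc4)(c5ccccc5)C(C)(C)C | intermediate
25 | angelic acid, (Z)-2-methylbut-2-enoic acid | C/C=C(/C)C(=O)O | starting material
26 | C5 angelate of 24 | C/C=C(/C)C(=O)O[C@H]1[C@@H]2OC(=O)[C@H](C)[C@@H]2CC[C@H](C)[C@@]1(OC(C)(C)O3)C3C[C@H](C)O[Si](c4ccccc4)(c5ccccc5)C(C)(C)C | intermediate
27 | C1,C2-diol (C2 epimers), C4 silyl ether | C/C=C(/C)C(=O)O[C@H]1[C@@H]2OC(=O)[C@H](C)[C@@H]2CC[C@H](C)[C@@]1(O)C(O)C[C@H](C)O[Si](c3ccccc3)(c4ccccc4)C(C)(C)C | intermediate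
28 | C2 ketone, C4 silyl ether | C/C=C(/C)C(=O)O[C@H]1[C@@H]2OC(=O)[C@H](C)[C@@H]2CC[C@H](C)[C@@]1(O)C(=O)C[C@H](C)O[Si](c3ccccc3)(c4ccccc4)C(C)(C)C | intermediate
29 | CNP0321985.2 | C/C=C(/C)C(=O)O[C@H]1[C@@H]2OC(=O)[C@H](C)[C@@H]2CC[C@H](C)[C@@]1(O)C(=O)C[C@H](C)O | target

## Step count and risk

Total step count: 18. Longest linear sequence: 18 steps, from 1 to 29; furan 5, (S)-propylene oxide 12 and angelic acid 25 enter as purchased.

**Step 3 (key step).** The most likely failure is insufficient facial discrimination by the auxiliary, which would give a mixture of diastereomeric bicycles. Competing ionisation of the 1-phenylethoxy group (which would give a racemic methoxy bicycle) and acid-induced oligomerisation of furan are secondary risks. All three arise because the cation is planar, small and very reactive. Fallback, from 2 to 7: the alkoxy-oxyallyl intermediate is generated by base instead of by acetal ionisation. Alcohol 2 opens epichlorohydrin under BF3·OEt2 catalysis to give 1-chloro-3-[(S)-1-phenylethoxy]propan-2-ol F1. Dess–Martin oxidation gives 1-chloro-3-[(S)-1-phenylethoxy]propan-2-one F2. Dehydrochlorination of F2 with Et3N in 2,2,2-trifluoroethanol in the presence of furan 5 should give the same cycloadduct 7, which is separated from its diastereomers by chromatography.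

**Step 10.** Three things can go wrong. The organolithium may attack C8 instead of C7, because the electronic bias from the C5 ether is modest. The sp2 organolithium may add sluggishly to the less strained [3.2.1] alkene. Benzylic metalation of the auxiliary may compete under forcing conditions. Fallback, from 16 to 24: the carbon is attached by carbonyl chemistry instead of carbometalation.
- Bridge-side hydroboration of 16 (BH3·THF, then NaOH, H2O2) and separation of the regioisomers gives the C7 alcohol F3.
- Dess–Martin oxidation gives the C7 ketone F4.
- The bridgehead C6 cannot enolise, so Me3SiOTf and Et3N followed by mild acid can only enolise toward C8 and expel the C9 oxygen, which gives the 6-hydroxycyclohept-8-en-7-one F5.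
- Esterification of the C6 hydroxyl with 2-(diethoxyphosphoryl)propanoic acid (DCC, DMAP) gives the phosphonate ester F6.
- An intramolecular Horner–Wadsworth–Emmons reaction (LiCl, DBU, MeCN) closes the dienyl butenolide F7.
- Hydrogenation over Pd/C adds hydrogen to C7 and C11 from the face of H6, saturates C8=C9 and removes the auxiliary, and so rejoins the route at 24 with C7 and C11 already set.

**Step 6 (with step 5).** The axial C10 methyl group lies on the same side as the intended approach of the oxidant and may erode or reverse the facial preference. The preceding Wittig reaction may be slow on the doubly flanked ketone and allow epimerisation at C10. Fallback, from 8 to 11: the polarity is reversed. If the methyl group, not the etheno bridge, decides the face, a carbon nucleophile will add to ketone 8 from the side of the etheno bridge, which is the required sense. 2-Lithio-1,3-dithiane (THF, −78 °C) then gives the dithianyl carbinol F8, and dethioacetalisation (MeI, CaCO3, aqueous MeCN) gives aldehyde 11 without an olefination step.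

**Step 7.** Reductive lithiation may be incomplete or may leave arene radical anion that reduces the aldehyde, and the dianion may be quenched by adventitious protons before it adds. Fallback, from 11 to 14: allylmagnesium bromide adds to 11 to give the homoallylic diol F9. Wacker oxidation (PdCl2, CuCl, O2, DMF–H2O) of the terminal alkene gives the β-hydroxy ketone F10, with the C2 carbinol and a C4 ketone. A hydroxyl-directed reduction then sets C4 relative to C2; the Evans–Saksena (anti) or Narasaka–Prasad (syn) protocol is chosen according to the C2 configuration formed in the allylation, to give the S carbinol. This returns triol 14 as a single C2 epimer.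

**Step 13.** Protonation may not discriminate well enough between the two faces of the enolate, or the epimer whose C11 hydrogen is on the concave face may enolise incompletely, leaving a mixture at C11. Fallback, from 21 to 24: C11 is set by hydrogen delivery instead of proton delivery. The enolate of 21 is selenenylated (LiN(i-Pr)2, PhSeBr) to the α-phenylselanyl lactone F11. Oxidation with H2O2 and syn elimination toward the methyl group give the α-methylene lactone F12. Hydrogenation under the conditions of step 14 adds hydrogen to C11 from the convex face and gives 24 directly; any endocyclic butenolide formed in the elimination is reduced from the same face.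

## Further compounds

F1 | step 3 | 1-chloro-3-[(S)-1-phenylethoxy]propan-2-ol (both carbinol epimers) | ClCC(O)CO[C@@H](C)c1ccccc1
F2 | step 3 | 1-chloro-3-[(S)-1-phenylethoxy]propan-2-one | ClCC(=O)CO[C@@H](C)c1ccccc1
F3 | step 10 | C7 alcohol of 16, hydroxyl on the side of the oxygen bridge | C[C@@H](c1ccccc1)O[C@H]1[C@H]2[C@H](O)C[C@H](O2)[C@H](C)[C@@]1(OC(C)(C)O3)C3C[C@H](C)O[Si](c4ccccc4)(c5ccccc5)C(C)(C)C
F4 | step 10 | C7 ketone of the oxygen-bridged bicycle | C[C@@H](c1ccccc1)O[C@H]1[C@H]2C(=O)C[C@H](O2)[C@H](C)[C@@]1(OC(C)(C)O3)C3C[C@H](C)O[Si](c4ccccc4)(c5ccccc5)C(C)(C)C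
F5 | step 10 | ring-opened 6-hydroxycyclohept-8-en-7-one | C[C@@H](c1ccccc1)O[C@H]1[C@H](O)C(=O)C=C[C@H](C)[C@@]1(OC(C)(C)O3)C3C[C@H](C)O[Si](c4ccccc4)(c5ccccc5)C(C)(C)C
F6 | step 10 | C6 2-(diethoxyphosphoryl)propanoate of F5 | C[C@@H](c1ccccc1)O[C@H]1[C@H](OC(=O)C(C)P(=O)(OCC)OCC)C(=O)C=C[C@H](C)[C@@]1(OC(C)(C)O3)C3C[C@H](C)O[Si](c4ccccc4)(c5ccccc5)C(C)(C)C
F7 | step 10 | dienyl butenolide (C7=C11 and C8=C9) | C[C@@H](c1ccccc1)O[C@H]1[C@@H]2OC(=O)C(C)=C2C=C[C@H](C)[C@@]1(OC(C)(C)O3)C3C[C@H](C)O[Si](c4ccccc4)(c5ccccc5)C(C)(C)C
F8 | step 6 | 3-(1,3-dithian-2-yl) carbinol from 8, hydroxyl cis to the oxygen bridge | C[C@@H](c1ccccc1)O[C@H]1[C@H]2C=C[C@H](O2)[C@H](C)[C@@]1(O)C3SCCCS3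
F9 | step 7 | homoallylic diol from 11 (C1 and C2 hydroxyls, terminal alkene) | C[C@@H](c1ccccc1)O[C@H]1[C@H]2C=C[C@H](O2)[C@H](C)[C@@]1(O)C(O)CC=C
F10 | step 7 | β-hydroxy ketone with the C2 carbinol and a C4 ketone | C[C@@H](c1ccccc1)O[C@H]1[C@H]2C=C[C@H](O2)[C@H](C)[C@@]1(O)C(O)CC(C)=O
F11 | step 13 | α-phenylselanyl lactone from 21 | C[C@@H](c1ccccc1)O[C@H]1[C@@H]2OC(=O)C(C)([Se]c6ccccc6)[C@@H]2C=C[C@H](C)[C@@]1(OC(C)(C)O3)C3C[C@H](C)O[Si](c4ccccc4)(c5ccccc5)C(C)(C)C
F12 | step 13 | α-methylene lactone | C[C@@H](c1ccccc1)O[C@H]1[C@@H]2OC(=O)C(=C)[C@@H]2C=C[C@H](C)[C@@]1(OC(C)(C)O3)C3C[C@H](C)O[Si](c4ccccc4)(c5ccccc5)C(C)(C)C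
A1 | alternative 1 | cis-dihydrocarvone, cis-2-methyl-5-(prop-1-en-2-yl)cyclohexanone | C[C@H]1CC[C@@H](C(C)=C)CC1=O
A2 | alternative 1 | cis-2-methyl-5-(prop-1-en-2-yl)cycloheptanone | C[C@H]1CC[C@@H](C(C)=C)CCC1=O
A3 | alternative 2 | 2-benzyloxy-3-methyl-6-[1-(tert-butyldimethylsilyloxy)propan-2-yl]cyclohept-4-enone | O=C1C[C@H]([C@@H](C)CO[Si](C)(C)C(C)(C)C)C=C[C@H](C)[C@@H]1OCc2ccccc2
A4 | alternative 3 | acetonide-protected bicyclic cis-lactone with the C1 methyl ester | CC1(C)O[C@H]2[C@@H]3OC(=O)[C@H](C)[C@@H]3CC[C@H](C)[C@]2(C(=O)OC)O1
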